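Eudesmane numbering is used (ring A: C1–C5, C10; ring B: C5–C10; C4 carbinol, C6 ester carbon, C7 isopropyl carbon). Ring B is disconnected at C6–C7: a C6 carbinol beside the C7 isopropyl group is the signature of a citronellal-type carbonyl-ene cyclization. The precursor is a ring A cyclohexane that already holds the C4 tertiary alcohol, a C5 formyl group and, on quaternary C10, the methyl and a 4-methylpent-3-enyl arm. Chelation between the C4 oxygen and the C6 aldehyde, mirroring the syn-diaxial C4–OH/C6–O pair of the target, steers a chair ene closure that forms ring B and sets C6 and C7 at once. Ring A derives from 3-methylcyclohexenone by asymmetric conjugate addition.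

Key step: step 4

Remark on the chemistry (assumption): the copper–NHC catalyst is taken to transfer the 4-methylpent-3-enyl group as it does simple primary alkyl Grignard reagents, and the ligand antipode that gives (R) at C10 is the one used.

Step 1
Reactants: 1 5-bromo-2-methylpent-2-ene; 2 3-methylcyclohex-2-en-1-one
Product: 5 (2S,3R)-2-(hydroxymethyl)-3-methyl-3-(4-methylpent-3-en-1-yl)cyclohexan-1-one, via (4-methylpent-3-en-1-yl)magnesium bromide 3 (not isolated), via bromomagnesium enolate 4 (not isolated)
Conditions: 1, Mg, Et2O; then slow addition to 2, Cu(OTf)2 (3 mol %), chiral N-mesityl-N′-(2-hydroxyalkyl)imidazolinium salt (NHC precursor, 4 mol %), Et2O, 0 °C; then CH2O (gas), −78 °C; aq. NH4Cl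
Reagents that add atoms: formaldehyde (C=O)
Why: Copper–NHC-catalysed asymmetric conjugate addition of a Grignard reagent to a β-substituted cyclic enone sets quaternary C10, and the regiodefined magnesium enolate is trapped at C5 in an aldol reaction with formaldehyde, which should enter opposite the bulkier 4-methylpent-3-enyl arm (CH2OH cis to the C10 methyl).

Step 2
Reactants: 5 (2S,3R)-2-(hydroxymethyl)-3-methyl-3-(4-methylpent-3-en-1-yl)cyclohexan-1-one
Product: 6 (1S,2S,3R)-2-(hydroxymethyl)-1,3-dimethyl-3-(4-methylpent-3-en-1-yl)cyclohexan-1-ol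
Conditions: MeMgBr (3 equiv), CeCl3, THF, −78 → 0 °C; aq. NH4Cl
Reagents that add atoms: methylmagnesium bromide (C[Mg]Br)
Why: Grignard 1,2-addition with CeCl3 (which suppresses enolisation and retro-aldol) should occur on the chair with equatorial hydroxymethyl and axial C10 methyl by equatorial attack away from that syn-axial methyl, giving the axial C4 hydroxyl cis to both the C10 methyl and the hydroxymethyl group.

Step 3
Reactants: 6 (1S,2S,3R)-2-(hydroxymethyl)-1,3-dimethyl-3-(4-methylpent-3-en-1-yl)cyclohexan-1-ol
Product: 7 (1R,2S,6R)-2-hydroxy-2,6-dimethyl-6-(4-methylpent-3-en-1-yl)cyclohexane-1-carbaldehyde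
Conditions: TEMPO (10 mol %), PhI(OAc)2 (1.1 equiv), CH2Cl2, 0 °C → rt; crude product used at once
Reagents that add atoms: none
Why: Oxoammonium (TEMPO) oxidation is selective for the primary alcohol and should leave the tertiary alcohol, the alkene and the epimerisable C5 centre untouched under near-neutral conditions.

Step 4
Reactants: 7 (1R,2S,6R)-2-hydroxy-2,6-dimethyl-6-(4-methylpent-3-en-1-yl)cyclohexane-1-carbaldehyde
Product: 8 (1R,2S,4aR,8S,8aS)-4a,8-dimethyl-2-(prop-1-en-2-yl)decahydronaphthalene-1,8-diol
Conditions: Me2AlCl (2.2 equiv), CH2Cl2, −78 → −20 °C; then H2O, aq. potassium sodium tartrate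
Reagents that add atoms: none
Why: Me2AlCl binds the C4 oxygen and the C6 carbonyl oxygen in a six-membered chelate and scavenges protons; the activated aldehyde carbon C6 is attacked by C7 of the trisubstituted alkene while a hydrogen of a C11 methyl passes to oxygen, giving the homoallylic alcohol with an isopropenyl group. The closest known reaction is the Lewis acid-promoted intramolecular carbonyl-ene reaction of the citronellal-to-isopulegol kind (type 1), here under chelation control. Ring B is closed by the C6–C7 bond through a six-membered chair in which both reacting π-bonds (C6=O and C7=C11) are exocyclic to the new ring (exo,exo mode). At C6 the chelate holds the carbonyl oxygen on the face of the axial C4 oxygen, and an equatorial C6–O would clash (syn-pentane) with the equatorial C4 methyl, so the new hydroxyl should be axial, syn to C4–OH and C10–CH3. At C7 the forming isopropenyl group should take the equatorial position of the chair. The step needs ene closure to outrun dehydration and retro-aldol cleavage of the β-hydroxy aldehyde; the low temperature, the non-protic Lewis acid and the trans-diequatorial C5/C10 arms (already fixed, hence the trans ring fusion) should secure this.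

Step 5
Reactants: 8 (1R,2S,4aR,8S,8aS)-4a,8-dimethyl-2-(prop-1-en-2-yl)decahydronaphthalene-1,8-diol
Product: 9 (1R,2S,4aR,8S,8aS)-4a,8-dimethyl-2-(propan-2-yl)decahydronaphthalene-1,8-diol
Conditions: H2 (1 atm), PtO2 (5 mol %), EtOAc, rt
Reagents that add atoms: none
Why: Heterogeneous catalytic hydrogenation of the unhindered 1,1-disubstituted alkene should give the isopropyl group without creating a stereocentre.

Step 6
Reactants: 9 (1R,2S,4aR,8S,8aS)-4a,8-dimethyl-2-(propan-2-yl)decahydronaphthalene-1,8-diol; 10 2-(diethoxyphosphoryl)acetic acid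
Product: 11 (1R,2S,4aR,8S,8aS)-8-hydroxy-4a,8-dimethyl-2-(propan-2-yl)decahydronaphthalen-1-yl 2-(diethoxyphosphoryl)acetate
Conditions: DCC (1.5 equiv), DMAP (0.3 equiv), CH2Cl2, 0 °C → rt
Reagents that add atoms: none
Why: Steglich esterification should acylate the secondary C6 hydroxyl in preference to the tertiary C4 hydroxyl, the small and highly reactive activated phosphonoacetyl species being suited to the axial, hindered alcohol.

Step 7
Reactants: 11 (1R,2S,4aR,8S,8aS)-8-hydroxy-4a,8-dimethyl-2-(propan-2-yl)decahydronaphthalen-1-yl 2-(diethoxyphosphoryl)acetate; 12 3-hydroxybenzaldehyde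
Product: 13 (1R,2S,4aR,8S,8aS)-8-hydroxy-4a,8-dimethyl-2-(propan-2-yl)decahydronaphthalen-1-yl (2E)-3-(3-hydroxyphenyl)prop-2-enoate (CNP0283603.1)
Conditions: LiCl (3 equiv), DBU (2.5 equiv), MeCN, rt
Reagents that add atoms: none
Why: Horner–Wadsworth–Emmons olefination of the stabilised phosphonate should give the (E)-cinnamate, the free phenol being tolerated because its phenoxide is meta to, and not conjugated with, the aldehyde.

Compound list
1 | 5-bromo-2-methylpent-2-ene | CC(C)=CCCBr | starting material
2 | 3-methylcyclohex-2-en-1-one | CC1=CC(=O)CCC1 | starting material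
3 | (4-methylpent-3-en-1-yl)magnesium bromide | CC(C)=CCC[Mg]Br | intermediate
4 | bromomagnesium (3R)-3-methyl-3-(4-methylpent-3-en-1-yl)cyclohex-1-en-1-olate | CC(C)=CCC[C@@]1(C)CCCC(O[Mg]Br)=C1 | intermediate
5 | (2S,3R)-2-(hydroxymethyl)-3-methyl-3-(4-methylpent-3-en-1-yl)cyclohexan-1-one | CC(C)=CCC[C@@]1(C)CCCC(=O)[C@@H]1CO | intermediate
6 | (1S,2S,3R)-2-(hydroxymethyl)-1,3-dimethyl-3-(4-methylpent-3-en-1-yl)cyclohexan-1-ol | CC(C)=CCC[C@@]1(C)CCC[C@](C)(O)[C@@H]1CO | intermediate
7 | (1R,2S,6R)-2-hydroxy-2,6-dimethyl-6-(4-methylpent-3-en-1-yl)cyclohexane-1-carbaldehyde | CC(C)=CCC[C@@]1(C)CCC[C@](C)(O)[C@@H]1C=O | intermediate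
8 | (1R,2S,4aR,8S,8aS)-4a,8-dimethyl-2-(prop-1-en-2-yl)decahydronaphthalene-1,8-diol | CC(=C)[C@@H]1CC[C@@]2(C)CCC[C@](C)(O)[C@@H]2[C@@H]1O | intermediate
9 | (1R,2S,4aR,8S,8aS)-4a,8-dimethyl-2-(propan-2-yl)decahydronaphthalene-1,8-diol | CC(C)[C@@H]1CC[C@@]2(C)CCC[C@](C)(O)[C@@H]2[C@@H]1O | intermediate
10 | 2-(diethoxyphosphoryl)acetic acid | CCOP(=O)(CC(=O)O)OCC | starting material
11 | (1R,2S,4aR,8S,8aS)-8-hydroxy-4a,8-dimethyl-2-(propan-2-yl)decahydronaphthalen-1-yl 2-(diethoxyphosphoryl)acetate | CC(C)[C@@H]1CC[C@@]2(C)CCC[C@](C)(O)[C@@H]2[C@@H]1OC(=O)CP(=O)(OCC)OCC | intermediate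
12 | 3-hydroxybenzaldehyde | O=Cc1cccc(O)c1 | starting material
13 | (1R,2S,4aR,8S,8aS)-8-hydroxy-4a,8-dimethyl-2-(propan-2-yl)decahydronaphthalen-1-yl (2E)-3-(3-hydroxyphenyl)prop-2-enoate | CC(C)[C@@H]1CC[C@@]2(C)CCC[C@](C)(O)[C@@H]2[C@@H]1OC(=O)/C=C/c1cccc(O)c1 | target

Total step count: 7. Longest linear sequence: 7 steps (1 and 2 to 13).

Steps most likely to fail

Step 1. The face selection at C5 rests on a small size difference between the two C10 substituents (CH3 against CH2R), so trapping from both enolate faces, giving a mixture of C5 epimers, is the likely failure; incomplete enantioface control in the conjugate addition is a second one. The fallback sets out from 2 and Grignard reagent 3: the same conjugate addition is run, but enolate 4 is quenched with TMSCl/Et3N and the trimethylsilyl enol ether F1 is isolated. F1 is then hydroxymethylated with aqueous formaldehyde under a chiral Sc(OTf)3–2,2′-bipyridine-diol catalyst (Mukaiyama aldol in aqueous DME, −20 °C), so that the catalyst and not the substrate chooses the C5 face. This comes back to the route at ketol 5.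

Step 4. The β-hydroxy aldehyde may lose water or undergo retro-aldol cleavage under the Lewis acid, or the developing tertiary cation at C11 may be captured by chloride or by the C4 oxygen instead of losing a proton. The fallback sets out from aldehyde 7 and closes ring B by a radical route: thiol-catalysed radical-chain hydroacylation (tert-dodecanethiol cat., AIBN, dioxane, 80 °C) generates the C6 acyl radical, which adds 6-exo to C7, and the tertiary C11 radical takes hydrogen from the thiol to give the hydroxy ketone F2 with the isopropyl group in place. Reduction of F2 with LiAlH4 (THF, 0 °C), by hydride delivery to the open face opposite C10–CH3 and C4–OH, should give the axial C6 alcohol. This comes back to the route at diol 9 and by-passes step 5.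

Step 6. Acylation of the axial C6 hydroxyl, flanked by the syn-axial C10 methyl and C4 hydroxyl and by the C7 isopropyl group, may stall at the O-acylisourea stage or divert to N-acylurea. The fallback sets out from diol 9: bromoacetyl bromide and pyridine (CH2Cl2, −20 °C) give the bromoacetate F3 through a small, very reactive acyl halide, and an Arbuzov reaction with P(OEt)3 (neat, 90 °C) converts F3 into the phosphonate. This comes back to the route at 11.

Further compounds
F1 | step 1 | trimethyl{[(3R)-3-methyl-3-(4-methylpent-3-en-1-yl)cyclohex-1-en-1-yl]oxy}silane | CC(C)=CCC[C@@]1(C)CCCC(O[Si](C)(C)C)=C1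
F2 | step 4 | (2S,4aR,8S,8aR)-8-hydroxy-4a,8-dimethyl-2-(propan-2-yl)octahydronaphthalen-1(2H)-one | CC(C)[C@@H]1CC[C@@]2(C)CCC[C@](C)(O)[C@@H]2C1=O
F3 | step 6 | (1R,2S,4aR,8S,8aS)-8-hydroxy-4a,8-dimethyl-2-(propan-2-yl)decahydronaphthalen-1-yl 2-bromoacetate | CC(C)[C@@H]1CC[C@@]2(C)CCC[C@](C)(O)[C@@H]2[C@@H]1OC(=O)CBr
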